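**Retrosynthetic overview**
- The target comes from its 5‑O‑methyl, 5'‑O‑isopropyl ether by one BCl3 operation (chelation‑controlled 5‑O‑demethylation plus isopropyl ether cleavage).
- Key disconnection: the C2–C1' bond is made last, by direct C2–H zincation of a preformed 3,5,7,8‑tetramethoxychromone and Negishi coupling with a B‑ring aryl bromide. This replaces the usual chalcone or 1,3‑diketone cyclisation that carries the B ring from the start.
- The chromone comes from an ω‑methoxy‑2‑hydroxyacetophenone plus a one‑carbon unit (enaminone annulation).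
- The ketone comes from 1,2,3,5‑tetramethoxybenzene and methoxyacetyl chloride (Friedel–Crafts with selective ortho‑demethylation); the aryl bromide comes from 3‑bromo‑4‑methoxyphenol.
- Ring order: ring A is bought, ring C (pyranone) is closed next, ring B is attached last.

Assumption: the target is achiral (no stereocentre, no stereogenic alkene, freely rotating aryl–chromone bond), so "single enantiomer" needs no stereocontrol. Compounds 1, 2, 5, 8, 9 and the TMP2Zn·2MgCl2·2LiCl and BCl3 solutions are taken as purchased.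

**Step 1**
Reactants: 1 1,2,3,5‑tetramethoxybenzene; 2 methoxyacetyl chloride
Product: 4 1‑(2‑hydroxy‑3,4,6‑trimethoxyphenyl)‑2‑methoxyethan‑1‑one, via 2‑methoxy‑1‑(2,3,4,6‑tetramethoxyphenyl)ethan‑1‑one 3 (not isolated)
Conditions: AlCl3 (2.5 equiv), CH2Cl2/Et2O, 0 °C → rt, 12 h; ice‑water
Reagents that add atoms: methoxyacetyl chloride, COCC(Cl)=O
Why: Friedel–Crafts acylation at one of the two equivalent free ring positions (each flanked by two OMe groups) gives the AlCl3‑chelated ketone, which then loses the sterically compressed 2‑OMe (between C=O and the 3‑OMe) by chelation‑assisted ortho‑demethylation, the usual outcome when this arene is acylated with AlCl3.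

**Step 2**
Reactants: 4 1‑(2‑hydroxy‑3,4,6‑trimethoxyphenyl)‑2‑methoxyethan‑1‑one; 5 N,N‑dimethylformamide dimethyl acetal
Product: 7 3,5,7,8‑tetramethoxy‑4H‑chromen‑4‑one, via 3‑(dimethylamino)‑2‑methoxypropenone 6 (not isolated)
Conditions: DMF‑DMA (3 equiv), PhMe, 100 °C, 4 h; concentrate; conc. HCl, CH2Cl2, 40 °C, 1 h
Reagents that add atoms: N,N‑dimethylformamide dimethyl acetal, COC(OC)N(C)C
Why: Condensation of the activated α‑methylene with DMF‑DMA gives the enaminone, and acid‑promoted intramolecular oxa‑Michael addition of the only free phenol with loss of Me2NH closes the pyranone (enaminone chromone synthesis), the 6'‑OMe staying methylated so that only the 5,7,8‑oxygenation pattern can form.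

**Step 3**
Reactants: 8 3‑bromo‑4‑methoxyphenol; 9 2‑bromopropane
Product: 10 2‑bromo‑1‑methoxy‑4‑(propan‑2‑yloxy)benzene
Conditions: K2CO3, DMF, 60 °C, 6 h
Reagents that add atoms: 2‑bromopropane, CC(C)Br
Why: Williamson etherification (SN2 O‑alkylation of the phenoxide) masks the acidic phenol for the organozinc step with a group that BCl3 removes in step 5 while leaving ordinary aryl methyl ethers.

**Step 4 (key step)**
Reactants: 7 3,5,7,8‑tetramethoxy‑4H‑chromen‑4‑one; 10 2‑bromo‑1‑methoxy‑4‑(propan‑2‑yloxy)benzene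
Product: 12 3,5,7,8‑tetramethoxy‑2‑[2‑methoxy‑5‑(propan‑2‑yloxy)phenyl]‑4H‑chromen‑4‑one, via bis(chromon‑2‑yl)zinc 11 (not isolated)
Conditions: TMP2Zn·2MgCl2·2LiCl (0.6 equiv), THF, −30 → 25 °C, 1 h; then 10 (0.9 equiv), Pd(OAc)2 (3 mol %), SPhos (6 mol %), THF, 50 °C, 12 h
Reagents that add atoms: none
Why: With C3 blocked by OMe, the only pyranone C–H is C2–H, acidified by the ring oxygen, the 3‑OMe and Mg2+ complexation of the C4 carbonyl, so the TMP‑zinc amide zincates there (Knochel‑type directed C–H zincation of a chromone) to a species that cannot β‑eliminate, and both chromonyl groups then transfer to the aryl bromide in a Pd/SPhos Negishi cross‑coupling.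

**Step 5**
Reactants: 12 3,5,7,8‑tetramethoxy‑2‑[2‑methoxy‑5‑(propan‑2‑yloxy)phenyl]‑4H‑chromen‑4‑one
Product: 14 5,5'‑dihydroxy‑3,7,8,2'‑tetramethoxyflavone, via 5‑hydroxy‑5'‑isopropoxy flavone 13 (not isolated)
Conditions: BCl3 (1 M in CH2Cl2, 3.5 equiv), CH2Cl2, −78 → 0 °C, 2 h; MeOH, then aq. NaHCO3
Reagents that add atoms: none
Why: BCl3 binds the C4 carbonyl and cleaves the peri 5‑OMe through a six‑membered chelate (chelation‑controlled demethylation), then dealkylates the secondary isopropyl aryl ether (Lewis‑acid ether cleavage) much faster than the non‑chelated primary methyl ethers at C3, C7, C8 and C2'.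

**Compound list**
1 | 1,2,3,5‑tetramethoxybenzene | COc1cc(OC)c(OC)c(OC)c1 | starting material
2 | methoxyacetyl chloride | COCC(Cl)=O | starting material
3 | 2‑methoxy‑1‑(2,3,4,6‑tetramethoxyphenyl)ethan‑1‑one | COCC(=O)c1c(OC)cc(OC)c(OC)c1OC | intermediate
4 | 1‑(2‑hydroxy‑3,4,6‑trimethoxyphenyl)‑2‑methoxyethan‑1‑one | COCC(=O)c1c(OC)cc(OC)c(OC)c1O | intermediate
5 | N,N‑dimethylformamide dimethyl acetal | COC(OC)N(C)C | starting material
6 | (Z)‑3‑(dimethylamino)‑1‑(2‑hydroxy‑3,4,6‑trimethoxyphenyl)‑2‑methoxyprop‑2‑en‑1‑one (geometry of no consequence) | CN(C)/C=C(\OC)C(=O)c1c(OC)cc(OC)c(OC)c1O | intermediate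
7 | 3,5,7,8‑tetramethoxy‑4H‑chromen‑4‑one | COc1coc2c(OC)c(OC)cc(OC)c2c1=O | intermediate
8 | 3‑bromo‑4‑methoxyphenol | COc1ccc(O)cc1Br | starting material
9 | 2‑bromopropane | CC(C)Br | starting material
10 | 2‑bromo‑1‑methoxy‑4‑(propan‑2‑yloxy)benzene | COc1ccc(OC(C)C)cc1Br | intermediate
11 | bis(3,5,7,8‑tetramethoxy‑4‑oxo‑4H‑chromen‑2‑yl)zinc (MgCl2/LiCl complex) | COc1c([Zn]c2oc3c(OC)c(OC)cc(OC)c3c(=O)c2OC)oc2c(OC)c(OC)cc(OC)c2c1=O | intermediate
12 | 3,5,7,8‑tetramethoxy‑2‑[2‑methoxy‑5‑(propan‑2‑yloxy)phenyl]‑4H‑chromen‑4‑one | COc1ccc(OC(C)C)cc1-c1oc2c(OC)c(OC)cc(OC)c2c(=O)c1OC | intermediate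
13 | 5‑hydroxy‑3,7,8‑trimethoxy‑2‑[2‑methoxy‑5‑(propan‑2‑yloxy)phenyl]‑4H‑chromen‑4‑one | COc1ccc(OC(C)C)cc1-c1oc2c(OC)c(OC)cc(O)c2c(=O)c1OC | intermediate
14 | 5,5'‑dihydroxy‑3,7,8,2'‑tetramethoxyflavone (achiral) | COc1ccc(O)cc1-c1oc2c(OC)c(OC)cc(O)c2c(=O)c1OC | target

**Step count:** 5 steps in total. Longest linear sequence: 4 steps (steps 1, 2, 4, 5).

**Three steps most likely to fail, with fallbacks**

Step 4 (C2–H zincation and hindered Negishi coupling). The fallback sets out from 4 and 10 and returns at 12. It gives up the cross‑coupling and builds the C2–aryl bond by the classical acylative (Baker–Venkataraman type) annulation. Bromide 10 undergoes Br/Li exchange (n‑BuLi, THF, −78 °C) to [2‑methoxy‑5‑(propan‑2‑yloxy)phenyl]lithium F1. Carboxylation with CO2 and HCl work‑up gives 2‑methoxy‑5‑(propan‑2‑yloxy)benzoic acid F2. DCC (0.5 equiv, CH2Cl2) converts this to 2‑methoxy‑5‑(propan‑2‑yloxy)benzoic anhydride F3. The dianion of ketone 4 (LiHMDS, 3 equiv, THF, −78 °C → rt) is C‑aroylated by the anhydride to 1‑(2‑hydroxy‑3,4,6‑trimethoxyphenyl)‑2‑methoxy‑3‑[2‑methoxy‑5‑(propan‑2‑yloxy)phenyl]propane‑1,3‑dione F4 (racemic, enolisable). Cyclodehydration (AcOH, cat. H2SO4, 90 °C) then gives 12.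

Step 5 (BCl3 may also attack the 3‑OMe or 8‑OMe). The fallback sets out from 8, uses 7 through zinc reagent 11, and returns at 14. The two unmaskings are separated and made orthogonal. Phenol 8 is benzylated (BnBr, K2CO3, DMF) to 4‑(benzyloxy)‑2‑bromo‑1‑methoxybenzene F5. Coupling with 11 as in step 4 gives 2‑[5‑(benzyloxy)‑2‑methoxyphenyl]‑3,5,7,8‑tetramethoxy‑4H‑chromen‑4‑one F6. Only the chelated 5‑OMe is then cleaved under the mildest conditions (AlCl3, MeCN, rt → 40 °C; dil. HCl) to give 2‑[5‑(benzyloxy)‑2‑methoxyphenyl]‑5‑hydroxy‑3,7,8‑trimethoxy‑4H‑chromen‑4‑one F7. Hydrogenolysis (H2, Pd/C, EtOAc/MeOH) of the benzyl ether gives 14.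

Step 1 (the acid chloride/AlCl3 pair may cleave the side‑chain ether or demethylate unselectively). The fallback sets out from 1 and returns at 4. Acylation and demethylation are uncoupled, and the Friedel–Crafts reaction is replaced by directed ortho‑metalation. Arene 1 is lithiated between two methoxy groups (n‑BuLi, TMEDA, THF, 0 °C) to 2,3,4,6‑tetramethoxyphenyllithium F8. Acylation with the Weinreb amide N,2‑dimethoxy‑N‑methylacetamide (−78 °C → 0 °C) gives ketone 3, now isolated. A separate, titrated chelation‑controlled demethylation of the buttressed 2‑OMe (BCl3, 1.05 equiv, CH2Cl2, −78 → −20 °C) then gives 4.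

**Further compounds**
F1 | step 4 | [2‑methoxy‑5‑(propan‑2‑yloxy)phenyl]lithium | COc1ccc(OC(C)C)cc1[Li]
F2 | step 4 | 2‑methoxy‑5‑(propan‑2‑yloxy)benzoic acid | COc1ccc(OC(C)C)cc1C(O)=O
F3 | step 4 | 2‑methoxy‑5‑(propan‑2‑yloxy)benzoic anhydride | COc1ccc(OC(C)C)cc1C(=O)OC(=O)c1cc(OC(C)C)ccc1OC
F4 | step 4 | 1‑(2‑hydroxy‑3,4,6‑trimethoxyphenyl)‑2‑methoxy‑3‑[2‑methoxy‑5‑(propan‑2‑yloxy)phenyl]propane‑1,3‑dione (racemic) | COC(C(=O)c1c(OC)cc(OC)c(OC)c1O)C(=O)c1cc(OC(C)C)ccc1OC
F5 | step 5 | 4‑(benzyloxy)‑2‑bromo‑1‑methoxybenzene | COc1ccc(OCc2ccccc2)cc1Br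
F6 | step 5 | 2‑[5‑(benzyloxy)‑2‑methoxyphenyl]‑3,5,7,8‑tetramethoxy‑4H‑chromen‑4‑one | COc1ccc(OCc2ccccc2)cc1-c1oc2c(OC)c(OC)cc(OC)c2c(=O)c1OC
F7 | step 5 | 2‑[5‑(benzyloxy)‑2‑methoxyphenyl]‑5‑hydroxy‑3,7,8‑trimethoxy‑4H‑chromen‑4‑one | COc1ccc(OCc2ccccc2)cc1-c1oc2c(OC)c(OC)cc(O)c2c(=O)c1OC
F8 | step 1 | 2,3,4,6‑tetramethoxyphenyllithium | [Li]c1c(OC)cc(OC)c(OC)c1OC
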